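**Retrosynthetic overview**
- Side-chain C3'–C4' bond: made last by a nickel-catalysed enantioconvergent radical coupling of an E-alkenyl iodide with racemic 2-bromopentan-3-one (key step; sets 4'R and keeps the E alkene).
- Oxirane: substrate-controlled epoxidation of a cyclohexa-1,3-diene; the alkenyl iodide comes from a terminal alkyne by methylalumination/iodinolysis.
- Cyclohexadiene: from a cyclohexenone by α'-methylation, dienyl triflate formation and formate reduction.
- Cyclohexenone with the quaternary/tertiary stereo pair: amine-catalysed asymmetric Michael–aldol annulation of a pyranone aldehyde with a silylated enynone.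
- Ring order: 4-pyranone (from pentan-3-one and methylmalonyl dichloride), then the carbocycle, then the oxirane.

Assumption: methylmalonyl dichloride, pent-1-yn-3-one and racemic 2-bromopentan-3-one are taken as catalogue chemicals; the α'-carbon created by the enolate methylation is carried as an epimer mixture because it becomes sp2 one step later.

**Step 1**
Reactants: 1 pentan-3-one; 2 2-methylpropanedioyl dichloride
Product: 3 6-ethyl-4-hydroxy-3,5-dimethyl-2H-pyran-2-one
Conditions: CH2Cl2, 0 °C → reflux (−2 HCl)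
Reagents that add atoms: none
Why: Effenberger-type pyranone synthesis, in which C-acylation of the ketone enol by one acid chloride and O-acylation (lactonisation) by the other give the 4-hydroxy-2-pyranone, with no stereocentre formed.

**Step 2**
Reactants: 3 6-ethyl-4-hydroxy-3,5-dimethyl-2H-pyran-2-one
Product: 4 6-ethyl-2-methoxy-3,5-dimethyl-4H-pyran-4-one
Conditions: MeOTf (1.1 equiv), CH2Cl2, 0 °C → rt
Reagents that add atoms: methyl trifluoromethanesulfonate COS(=O)(=O)C(F)(F)F
Why: Regioselective O-alkylation of the lactone carbonyl oxygen by the hard methylating agent gives a 2-methoxy-4-hydroxypyrylium ion that loses a proton to the 2-methoxy-4-pyranone, with no stereocentre formed.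

**Step 3**
Reactants: 4 6-ethyl-2-methoxy-3,5-dimethyl-4H-pyran-4-one
Product: 6 2-(6-methoxy-3,5-dimethyl-4-oxo-4H-pyran-2-yl)propanal, via lithiated pyranone 5 (not isolated)
Conditions: LiN(SiMe3)2 (2.2 equiv), THF, −78 °C; HCO2Et, −78 → 0 °C; 1 M HCl
Reagents that add atoms: ethyl formate CCOC=O
Why: Lateral (vinylogous) deprotonation of the 6-ethyl group followed by Claisen-type C-formylation, the second equivalent of base absorbing the more acidic product; the new centre is left racemic because it becomes the enamine carbon in step 5.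

**Step 4**
Reactants: 7 pent-1-yn-3-one; 8 ethynyltrimethylsilane
Product: 9 (E)-7-(trimethylsilyl)hept-4-en-6-yn-3-one
Conditions: Pd(OAc)2 (3 mol%), tris(2,6-dimethoxyphenyl)phosphine (3 mol%), THF, rt
Reagents that add atoms: none
Why: Palladium-catalysed donor–acceptor alkyne cross-coupling (Trost hydroalkynylation), in which syn addition of the alkynyl C–H bond across the ynone gives the E-enynone with full atom economy.

**Step 5**
Reactants: 6 2-(6-methoxy-3,5-dimethyl-4-oxo-4H-pyran-2-yl)propanal; 9 (E)-7-(trimethylsilyl)hept-4-en-6-yn-3-one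
Product: 11 (4R,5S)-4-(6-methoxy-3,5-dimethyl-4-oxo-4H-pyran-2-yl)-2,4-dimethyl-5-[(trimethylsilyl)ethynyl]cyclohex-2-en-1-one, via Michael adduct 10 (not isolated)
Conditions: 9-amino-9-deoxy-epi-quinidine or 9-amino-9-deoxy-epi-quinine (20 mol%, the pseudo-enantiomer that gives the drawn configuration), PhCO2H (40 mol%), toluene, 40 °C; then p-TsOH·H2O (20 mol%), 80 °C
Reagents that add atoms: none
Why: Amine-catalysed asymmetric Michael addition–aldol condensation (Robinson-type annulation), in which the E-enamine of 6 adds to C5 of the iminium-activated enone through an open synclinal transition state (acceptor hydrogen between methyl and pyranone, carbonyl arm next to the enamine nitrogen) that places the alkynyl group cis to the pyranone, the cinchona amine fixes the absolute sense as 4R,5S, and the ethyl ketone then condenses onto the neopentyl aldehyde.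

**Step 6**
Reactants: 11 (4R,5S)-4-(6-methoxy-3,5-dimethyl-4-oxo-4H-pyran-2-yl)-2,4-dimethyl-5-[(trimethylsilyl)ethynyl]cyclohex-2-en-1-one
Product: 13 (4R,5S)-4-(6-methoxy-3,5-dimethyl-4-oxo-4H-pyran-2-yl)-2,4,6-trimethyl-5-[(trimethylsilyl)ethynyl]cyclohex-2-en-1-one (C6 epimers), via lithium enolate 12 (not isolated)
Conditions: LiN(i-Pr)2 (1.1 equiv), THF, −78 °C; MeI, −78 → −20 °C
Reagents that add atoms: iodomethane CI
Why: Kinetic α'-deprotonation to the cross-conjugated enolate and C-methylation (enolate alkylation); the new C6 centre is erased in step 7 and C4/C5 are untouched.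

**Step 7**
Reactants: 13 (4R,5S)-4-(6-methoxy-3,5-dimethyl-4-oxo-4H-pyran-2-yl)-2,4,6-trimethyl-5-[(trimethylsilyl)ethynyl]cyclohex-2-en-1-one
Product: 15 (3S,4R)-4-(6-methoxy-3,5-dimethyl-4-oxo-4H-pyran-2-yl)-2,4,6-trimethyl-3-[(trimethylsilyl)ethynyl]cyclohexa-1,5-dien-1-yl trifluoromethanesulfonate, via potassium dienolate 14 (not isolated)
Conditions: KN(SiMe3)2 (1.2 equiv), THF, −78 °C; PhNTf2, −78 → 0 °C; cold 1 M HCl wash
Reagents that add atoms: N-phenylbis(trifluoromethanesulfonimide) O=S(=O)(N(c1ccccc1)S(=O)(=O)C(F)(F)F)C(F)(F)F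
Why: The only remaining α'-hydrogen is removed to give the cross-conjugated dienolate, which is O-sulfonylated (enol triflate formation) without touching the two stereocentres.

**Step 8**
Reactants: 15 (3S,4R)-4-(6-methoxy-3,5-dimethyl-4-oxo-4H-pyran-2-yl)-2,4,6-trimethyl-3-[(trimethylsilyl)ethynyl]cyclohexa-1,5-dien-1-yl trifluoromethanesulfonate
Product: 17 6-[(1R,6S)-6-ethynyl-1,3,5-trimethylcyclohexa-2,4-dien-1-yl]-2-methoxy-3,5-dimethyl-4H-pyran-4-one, via silyl diene 16 (not isolated)
Conditions: Pd(OAc)2 (5 mol%), PPh3 (10 mol%), HCO2H, Et3N, DMF, 60 °C; then K2CO3, MeOH, rt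
Reagents that add atoms: none
Why: Palladium-catalysed formate reduction of the dienyl triflate (oxidative addition, decarboxylation of formate to a palladium hydride, reductive elimination) gives the cyclohexa-1,3-diene, and methanolysis then removes the alkynyl silane, the stereocentres being unaffected.

**Step 9**
Reactants: 17 6-[(1R,6S)-6-ethynyl-1,3,5-trimethylcyclohexa-2,4-dien-1-yl]-2-methoxy-3,5-dimethyl-4H-pyran-4-one
Product: 19 6-[(1R,6S)-6-[(E)-1-iodoprop-1-en-2-yl]-1,3,5-trimethylcyclohexa-2,4-dien-1-yl]-2-methoxy-3,5-dimethyl-4H-pyran-4-one, via alkenylalane 18 (not isolated)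
Conditions: AlMe3 (3 equiv), (C5H5)2ZrCl2 (25 mol%), CH2Cl2, 0 °C → rt; then I2, THF, −30 °C
Reagents that add atoms: trimethylaluminium C[Al](C)C; iodine II
Why: Zirconium-catalysed syn-methylalumination of the terminal alkyne (Negishi carboalumination) puts methyl on the internal and aluminium on the terminal carbon, and iodinolysis with retention gives the E-alkenyl iodide.

**Step 10**
Reactants: 19 6-[(1R,6S)-6-[(E)-1-iodoprop-1-en-2-yl]-1,3,5-trimethylcyclohexa-2,4-dien-1-yl]-2-methoxy-3,5-dimethyl-4H-pyran-4-one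
Product: 20 6-[(1R,4R,5S,6S)-5-[(E)-1-iodoprop-1-en-2-yl]-2,4,6-trimethyl-7-oxabicyclo[4.1.0]hept-2-en-4-yl]-2-methoxy-3,5-dimethyl-4H-pyran-4-one
Conditions: m-CPBA (1.05 equiv), NaHCO3, CH2Cl2, −20 → 0 °C, dark
Reagents that add atoms: 3-chloroperoxybenzoic acid OOC(=O)c1cccc(Cl)c1
Why: Prilezhaev epoxidation in which the iodoalkene is deactivated and the C2=C3 bond is flanked on both faces by the quaternary centre, so the peracid attacks C4=C5 from the face next to H-6, anti to both the pyranone and the iodopropenyl group, which sets the two oxirane carbons.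

**Step 11**
Reactants: 20 6-[(1R,4R,5S,6S)-5-[(E)-1-iodoprop-1-en-2-yl]-2,4,6-trimethyl-7-oxabicyclo[4.1.0]hept-2-en-4-yl]-2-methoxy-3,5-dimethyl-4H-pyran-4-one; 21 2-bromopentan-3-one (racemic, 2 equiv)
Product: 22 2-methoxy-3,5-dimethyl-6-[(1R,4R,5R,6S)-2,4,6-trimethyl-5-[(2E,4R)-4-methyl-5-oxohept-2-en-2-yl]-7-oxabicyclo[4.1.0]hept-2-en-4-yl]-4H-pyran-4-one
Conditions: NiCl2(MeOCH2CH2OMe) (10 mol%), C2-symmetric 2,2'-(propane-2,2-diyl)bis(4-phenyl-4,5-dihydrooxazole) (12 mol%, enantiomer giving the 4'R ketone), Mn powder (3 equiv), NaI (0.5 equiv), DMA, 0 °C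
Reagents that add atoms: none
Why: Proposed new method: a nickel-catalysed enantioconvergent reductive cross-electrophile coupling in which low-valent nickel inserts into the C–I bond with retention of the E geometry, bromine-atom abstraction from either enantiomer of 21 gives the same planar α-keto radical, and capture at nickel followed by reductive elimination under the chiral bis(oxazoline) ligand sets 4'R (a model coupling shows which ligand antipode gives this sense); the closest known reaction types are the stereoconvergent nickel/bis(oxazoline) alkenylation of racemic α-bromo ketones with alkenylzirconium reagents and asymmetric reductive alkenyl halide–secondary alkyl halide couplings, and the base-free conditions protect the epimerisable β,γ-unsaturated ketone.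

**Compound list**
1 | pentan-3-one | CCC(=O)CC | starting material
2 | 2-methylpropanedioyl dichloride (methylmalonyl dichloride) | CC(C(=O)Cl)C(=O)Cl | starting material
3 | 6-ethyl-4-hydroxy-3,5-dimethyl-2H-pyran-2-one | CCc1oc(=O)c(C)c(O)c1C | intermediate
4 | 6-ethyl-2-methoxy-3,5-dimethyl-4H-pyran-4-one | CCc1oc(OC)c(C)c(=O)c1C | intermediate
5 | lithiated pyranone, 6-(1-lithioethyl)-2-methoxy-3,5-dimethyl-4H-pyran-4-one | [Li]C(C)c1oc(OC)c(C)c(=O)c1C | intermediate
6 | 2-(6-methoxy-3,5-dimethyl-4-oxo-4H-pyran-2-yl)propanal (racemic) | O=CC(C)c1oc(OC)c(C)c(=O)c1C | intermediate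
7 | pent-1-yn-3-one | CCC(=O)C#C | starting material
8 | ethynyltrimethylsilane | C#C[Si](C)(C)C | starting material
9 | (E)-7-(trimethylsilyl)hept-4-en-6-yn-3-one | CCC(=O)/C=C/C#C[Si](C)(C)C | intermediate
10 | Michael adduct, (2R,3S)-2-(6-methoxy-3,5-dimethyl-4-oxo-4H-pyran-2-yl)-2-methyl-5-oxo-3-[(trimethylsilyl)ethynyl]heptanal | C[Si](C)(C)C#C[C@@H](CC(=O)CC)[C@@](C)(C=O)c1oc(OC)c(C)c(=O)c1C | intermediate
11 | (4R,5S)-4-(6-methoxy-3,5-dimethyl-4-oxo-4H-pyran-2-yl)-2,4-dimethyl-5-[(trimethylsilyl)ethynyl]cyclohex-2-en-1-one | C[Si](C)(C)C#C[C@H]1CC(=O)C(C)=C[C@@]1(C)c1oc(OC)c(C)c(=O)c1C | intermediate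
12 | lithium enolate of 11 (O–Li on C1, C1=C6) | C[Si](C)(C)C#C[C@H]1C=C(O[Li])C(C)=C[C@@]1(C)c1oc(OC)c(C)c(=O)c1C | intermediate
13 | (4R,5S)-4-(6-methoxy-3,5-dimethyl-4-oxo-4H-pyran-2-yl)-2,4,6-trimethyl-5-[(trimethylsilyl)ethynyl]cyclohex-2-en-1-one (C6 epimers) | C[Si](C)(C)C#C[C@H]1C(C)C(=O)C(C)=C[C@@]1(C)c1oc(OC)c(C)c(=O)c1C | intermediate
14 | potassium dienolate of 13 (O–K on C1, C1=C6) | C[Si](C)(C)C#C[C@H]1C(C)=C(O[K])C(C)=C[C@@]1(C)c1oc(OC)c(C)c(=O)c1C | intermediate
15 | (3S,4R)-4-(6-methoxy-3,5-dimethyl-4-oxo-4H-pyran-2-yl)-2,4,6-trimethyl-3-[(trimethylsilyl)ethynyl]cyclohexa-1,5-dien-1-yl trifluoromethanesulfonate | C[Si](C)(C)C#C[C@H]1C(C)=C(OS(=O)(=O)C(F)(F)F)C(C)=C[C@@]1(C)c1oc(OC)c(C)c(=O)c1C | intermediate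
16 | silyl diene, 2-methoxy-3,5-dimethyl-6-[(1R,6S)-1,3,5-trimethyl-6-[(trimethylsilyl)ethynyl]cyclohexa-2,4-dien-1-yl]-4H-pyran-4-one | C[Si](C)(C)C#C[C@H]1C(C)=CC(C)=C[C@@]1(C)c1oc(OC)c(C)c(=O)c1C | intermediate
17 | 6-[(1R,6S)-6-ethynyl-1,3,5-trimethylcyclohexa-2,4-dien-1-yl]-2-methoxy-3,5-dimethyl-4H-pyran-4-one | C#C[C@H]1C(C)=CC(C)=C[C@@]1(C)c1oc(OC)c(C)c(=O)c1C | intermediate
18 | alkenylalane, 6-[(1R,6S)-6-[(E)-1-(dimethylalumanyl)prop-1-en-2-yl]-1,3,5-trimethylcyclohexa-2,4-dien-1-yl]-2-methoxy-3,5-dimethyl-4H-pyran-4-one | C[Al](C)/C=C(\C)[C@H]1C(C)=CC(C)=C[C@@]1(C)c1oc(OC)c(C)c(=O)c1C | intermediate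
19 | 6-[(1R,6S)-6-[(E)-1-iodoprop-1-en-2-yl]-1,3,5-trimethylcyclohexa-2,4-dien-1-yl]-2-methoxy-3,5-dimethyl-4H-pyran-4-one | I/C=C(\C)[C@H]1C(C)=CC(C)=C[C@@]1(C)c1oc(OC)c(C)c(=O)c1C | intermediate
20 | 6-[(1R,4R,5S,6S)-5-[(E)-1-iodoprop-1-en-2-yl]-2,4,6-trimethyl-7-oxabicyclo[4.1.0]hept-2-en-4-yl]-2-methoxy-3,5-dimethyl-4H-pyran-4-one | I/C=C(\C)[C@H]1[C@]2(C)O[C@@H]2C(C)=C[C@@]1(C)c1oc(OC)c(C)c(=O)c1C | intermediate
21 | 2-bromopentan-3-one (racemic) | CCC(=O)C(C)Br | starting material
22 | 2-methoxy-3,5-dimethyl-6-[(1R,4R,5R,6S)-2,4,6-trimethyl-5-[(2E,4R)-4-methyl-5-oxohept-2-en-2-yl]-7-oxabicyclo[4.1.0]hept-2-en-4-yl]-4H-pyran-4-one | CCC(=O)[C@H](C)/C=C(\C)[C@H]1[C@]2(C)O[C@@H]2C(C)=C[C@@]1(C)c1oc(OC)c(C)c(=O)c1C | target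

**Totals and risks**
Total step count: 11. Longest linear sequence: 10 (steps 1–3 and 5–11, from pentan-3-one).

Most likely to fail, first: step 5. The enamine of 6 is a push–pull (vinylogous amide) system of low nucleophilicity, and both the cis relationship and the enantioselectivity of the quaternary/tertiary pair rest on a transition-state model, not on a tested case. The fallback sets out from 6 and returns to the route at 10. Silylation (Me3SiCl, Et3N) gives (E)-2-methoxy-3,5-dimethyl-6-[1-(trimethylsilyloxy)prop-1-en-2-yl]-4H-pyran-4-one F1. F1 is added to 9 in a Mukaiyama–Michael reaction under a chiral B-aryl oxazaborolidinium bis(trifluoromethanesulfonyl)imide Lewis acid at −78 °C. Aqueous acid work-up releases 10, which is closed to 11 with p-TsOH as before.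

Second: step 9. AlMe3 may complex or methylate the pyranone carbonyl, and the alkyne sits on a hindered carbon next to the quaternary centre. The fallback sets out from 17 and returns at 19. Copper-catalysed syn-borylmethylation (CuCl, Xantphos, NaOt-Bu, bis(pinacolato)diboron, MeI, THF, rt) gives 2-methoxy-3,5-dimethyl-6-[(1R,6S)-1,3,5-trimethyl-6-[(E)-1-(4,4,5,5-tetramethyl-1,3,2-dioxaborolan-2-yl)prop-1-en-2-yl]cyclohexa-2,4-dien-1-yl]-4H-pyran-4-one F2. Iododeboronation with retention (NaOH, I2, THF/H2O, 0 °C) then gives 19.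

Third: step 11. The enantioconvergent reductive coupling is untested for an α-bromo ketone partner, low-valent nickel could open the vinyl oxirane, and the bromo ketone can homocouple. The fallback sets out from 17 and returns at 22, and it leaves the reductive manifold. Alane 18 is generated as in step 9 and excess AlMe3 is removed in vacuo. 18 is then used as the nucleophile with racemic 21 under NiCl2(MeOCH2CH2OMe) and the same bis(oxazoline) ligand (as the enantiomer that furnishes 4'R in this coupling), with no Mn (Negishi-type stereoconvergent alkenylation, the established manifold for α-bromo ketones). This gives 2-methoxy-3,5-dimethyl-6-[(1R,6S)-1,3,5-trimethyl-6-[(2E,4R)-4-methyl-5-oxohept-2-en-2-yl]cyclohexa-2,4-dien-1-yl]-4H-pyran-4-one F3. F3 is epoxidised last with dimethyldioxirane (acetone, −40 °C) at the ring C4=C5 bond, anti to the pyranone and side chain, to reach 22.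

**Further compounds**
F1 | step 5 | (E)-2-methoxy-3,5-dimethyl-6-[1-(trimethylsilyloxy)prop-1-en-2-yl]-4H-pyran-4-one | C[Si](C)(C)O/C=C(\C)c1oc(OC)c(C)c(=O)c1C
F2 | step 9 | 2-methoxy-3,5-dimethyl-6-[(1R,6S)-1,3,5-trimethyl-6-[(E)-1-(4,4,5,5-tetramethyl-1,3,2-dioxaborolan-2-yl)prop-1-en-2-yl]cyclohexa-2,4-dien-1-yl]-4H-pyran-4-one | CC1(C)OB(/C=C(\C)[C@H]2C(C)=CC(C)=C[C@@]2(C)c2oc(OC)c(C)c(=O)c2C)OC1(C)C
F3 | step 11 | 2-methoxy-3,5-dimethyl-6-[(1R,6S)-1,3,5-trimethyl-6-[(2E,4R)-4-methyl-5-oxohept-2-en-2-yl]cyclohexa-2,4-dien-1-yl]-4H-pyran-4-one | CCC(=O)[C@H](C)/C=C(\C)[C@H]1C(C)=CC(C)=C[C@@]1(C)c1oc(OC)c(C)c(=O)c1C
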